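Ring A is not purchased but assembled from open-chain parts: an α′-diazo enone and a prenyl-bearing siloxyalkyne. The feature exploited is the contiguous substitution of ring A, where prenylated C8 lies between the oxygenated carbons C7 and C8a and C4a, next to C8a, carries the C4 methylene. In one operation (Wolff rearrangement, [2+2] cycloaddition, 4π opening, 6π closure) the bonds C8a–C8, C7–C6 and C8a–C4a form, prenyl is locked at C8, and O8a emerges free while O7 stays silylated. The precursor is an (S)-6-aryl-7-silyloxy-1-diazohept-3-en-2-one that already holds rings B and D and the C3 stereocentre from an Evans allylation. Mitsunobu etherification then closes ring C.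

Key step: step 12

Remarks on the chemistry
- Assumption: the [C@H] descriptor of the target is read as (3S) (priorities C2 > C1′ > C4 > H). Isoflavan numbering is used (O1, C2, C3, C4, C4a, C5–C8, C8a; ring B primed; ring D = the dimethylpyran).
- Chr = 2,2-dimethyl-5-(triisopropylsilyloxy)-2H-chromen-6-yl, that is rings B and D bonded through C1′, with O2′ as the silylated oxygen.
- O2′ is carried as a TIPS ether and not as an acetal. The last step is then a fluoride deprotection, so the finished ortho-prenylphenol (prone to chroman formation) and ring D never meet acid.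
- Only the alkyl TBS ether is removed before ring C is closed. O8a–H is then the only free phenol in the Mitsunobu step. A free O2′–H would compete by closing a five-membered dihydrobenzofuran, and a free O7–H by intermolecular etherification.
- The diazoketone is reached by allylation, cross-metathesis with butenone and diazo transfer. This avoids a γ-hydroxy ester that could lactonise, an ester-to-aldehyde adjustment, and any diazomethane-derived reagent.
- Bond book-keeping of the key step: besides the three bonds named above, the Wolff shift makes C6–C5 and breaks C8a–C5. The C8a–C6 bond of the ketene is cut again in the 4π opening. The cycloadduct carries its alkenyl group on the sp3 carbon, so it is a 4-alkenylcyclobut-2-enone.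
- Light: only wavelengths above 400 nm are admitted. The diazoketone should absorb there, whereas the photochromic 2H-chromene should not.

Step 1
Reactants: 1 2,4-dihydroxybenzaldehyde; 2 3-methylbut-2-enal
Product: 4 5-hydroxy-2,2-dimethyl-2H-chromene-6-carbaldehyde, via ortho-quinone methide 3 (not isolated)
Conditions: Ca(OH)2, MeOH, rt
Reagents that add atoms: none
Why: Aldol-type attack of resorcinol C3 on the enal, loss of water to 3 and oxa-6π electrocyclisation (the known chromenylation of resorcinols with enals) should give the angular chromene, because the 2-OH is hydrogen-bonded to the formyl group and only the 4-OH can become the pyran oxygen.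

Step 2
Reactants: 4 5-hydroxy-2,2-dimethyl-2H-chromene-6-carbaldehyde
Product: 5 2,2-dimethyl-5-(triisopropylsilyloxy)-2H-chromene-6-carbaldehyde (Chr-CHO)
Conditions: TIPSOTf, 2,6-lutidine, CH2Cl2, 0 °C → rt
Reagents that add atoms: triisopropylsilyl triflate CC(C)[Si](OS(=O)(=O)C(F)(F)F)(C(C)C)C(C)C
Why: O-silylation of a hindered, hydrogen-bonded phenol calls for the silyl triflate, and the resulting TIPS ether should withstand ylides, amide bases, LiBH4 and mild acid until fluoride removes it in step 15.

Step 3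
Reactants: 5 Chr-CHO
Product: 7 Chr-acetaldehyde, via enol ether 6 (not isolated)
Conditions: MeOCH2PPh3Cl, KOtBu, THF, 0 °C; then 2 M HCl, THF, rt
Reagents that add atoms: (methoxymethyl)triphenylphosphonium chloride COC[P+](c1ccccc1)(c1ccccc1)c1ccccc1.[Cl-]; water O
Why: Wittig olefination with the methoxymethylene ylide and acid hydrolysis of the enol ether is the standard one-carbon homologation of an aryl aldehyde; protonation of the enol ether should outrun that of the ring D alkene, and aryl TIPS ethers tolerate dilute aqueous acid.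

Step 4
Reactants: 7 Chr-acetaldehyde
Product: 8 Chr-acetic acid
Conditions: NaClO2, NaH2PO4, 2-methylbut-2-ene, t-BuOH/H2O, 0 °C → rt
Reagents that add atoms: sodium chlorite [Na+].[O-]Cl=O
Why: Pinnick oxidation takes the aldehyde to the acid under buffered conditions, and the excess alkene should consume the hypochlorous acid before it can chlorinate the electron-rich arene or ring D.

Step 5
Reactants: 8 Chr-acetic acid; 9 (S)-4-benzyloxazolidin-2-one
Product: 11 (S)-4-benzyl-3-(Chr-acetyl)oxazolidin-2-one, via mixed pivalic anhydride 10 (not isolated)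
Conditions: t-BuCOCl, Et3N, THF, −20 °C; then LiCl, 9, −20 °C → rt
Reagents that add atoms: pivaloyl chloride CC(C)(C)C(=O)Cl (its atoms stay only in 10)
Why: N-acylation of the oxazolidinone through a mixed anhydride (LiCl/Et3N variant) should occur at the less hindered arylacetyl carbonyl and avoids an acid chloride and its HCl.

Step 6
Reactants: 11 (S)-4-benzyl-3-(Chr-acetyl)oxazolidin-2-one; 12 allyl iodide
Product: 14 (S)-4-benzyl-3-[(2S)-2-Chr-pent-4-enoyl]oxazolidin-2-one, via sodium Z-enolate 13 (not isolated)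
Conditions: NaN(SiMe3)2, THF, −78 °C; then 12, −78 → −40 °C
Reagents that add atoms: sodium bis(trimethylsilyl)amide C[Si](C)(C)[N-][Si](C)(C)C.[Na+] (sodium only, in 13)
Why: Evans alkylation, in which the chelated Z-enolate 13 is shielded on one face by the benzyl group of the (S)-auxiliary, so allyl iodide should enter from the other face and set the future C3 as S, in the sense known for arylacetyl imides.

Step 7
Reactants: 14 (S)-4-benzyl-3-[(2S)-2-Chr-pent-4-enoyl]oxazolidin-2-one
Product: 15 (2S)-2-Chr-pent-4-en-1-ol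
Conditions: LiBH4, H2O (1 equiv), Et2O, 0 °C
Reagents that add atoms: none
Why: Reductive removal of the auxiliary with LiBH4 in moist ether gives the primary alcohol; the transient α-aryl aldehyde should be reduced faster than it enolises, so C3 is kept, and the bulky TIPS group should not migrate to the new alkoxide.

Step 8
Reactants: 15 (2S)-2-Chr-pent-4-en-1-ol
Product: 16 tert-butyldimethyl[(2S)-2-Chr-pent-4-enyloxy]silane
Conditions: TBSCl, imidazole, DMF, rt
Reagents that add atoms: tert-butyldimethylsilyl chloride CC(C)(C)[Si](C)(C)Cl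
Why: Standard silylation masks the alcohol, which would otherwise add to the ketene of step 12, as an alkyl TBS ether that mild acid can later remove beside two aryl TIPS ethers.

Step 9
Reactants: 16 tert-butyldimethyl[(2S)-2-Chr-pent-4-enyloxy]silane; 17 but-3-en-2-one
Product: 18 (3E,6S)-7-(tert-butyldimethylsilyloxy)-6-Chr-hept-3-en-2-one
Conditions: 17 (3 equiv), second-generation Hoveyda–Grubbs catalyst [RuCl2(H2IMes)(=CH-C6H4-2-OiPr), 3 mol %], CH2Cl2, 40 °C
Reagents that add atoms: none
Why: Olefin cross-metathesis of a terminal alkene with an electron-poor vinyl ketone is selective for the E-enone, and the unstrained ring D alkene next to a quaternary carbon should not engage the ruthenium carbene.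

Step 10
Reactants: 18 (3E,6S)-7-(tert-butyldimethylsilyloxy)-6-Chr-hept-3-en-2-one
Product: 20 (3E,6S)-7-(tert-butyldimethylsilyloxy)-6-Chr-1-diazohept-3-en-2-one, via trifluoroacetyl diketone 19 (not isolated)
Conditions: LiN(SiMe3)2, THF, −78 °C; CF3CO2CH2CF3, −78 °C; aq NH4Cl; then MsN3, Et3N, H2O (1 equiv), MeCN, rt
Reagents that add atoms: methanesulfonyl azide CS(=O)(=O)N=[N+]=[N-]; 2,2,2-trifluoroethyl trifluoroacetate O=C(OCC(F)(F)F)C(F)(F)F (its atoms stay only in 19)
Why: Detrifluoroacetylative diazo transfer (kinetic deprotonation at the methyl group, Claisen-type trifluoroacetylation to 19, then reaction with the sulfonyl azide) is the established entry to α′-diazo enones, since acyl chloride/diazomethane routes suffer from dipolar cycloaddition to the enone; C3 lies δ to the carbonyl and is not touched.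

Step 11
Reactants: 21 ethyl 4-methylpent-3-enoate
Product: 24 triisopropyl(5-methylhex-4-en-1-ynyloxy)silane, via lithium dibromoenolate 22 (not isolated), via lithium ynolate 23 (not isolated)
Conditions: CH2Br2, lithium 2,2,6,6-tetramethylpiperidide, THF, −78 °C; 21; n-BuLi, −78 °C → rt; TIPSCl, −78 °C → rt
Reagents that add atoms: dibromomethane BrCBr; triisopropylsilyl chloride CC(C)[Si](Cl)(C(C)C)C(C)C; n-butyllithium [Li]CCCC (lithium only, in 22 and 23)
Why: Kowalski-type sequence, in which LiCHBr2 adds to the ester, enolisation gives 22, bromine–lithium exchange triggers the 1,2-shift of the prenyl group to ynolate 23, and the bulky silyl chloride should react at oxygen rather than at carbon.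

Step 12
Reactants: 20 (3E,6S)-7-(tert-butyldimethylsilyloxy)-6-Chr-1-diazohept-3-en-2-one; 24 triisopropyl(5-methylhex-4-en-1-ynyloxy)silane
Product: 29 6-[(2S)-3-(tert-butyldimethylsilyloxy)-2-Chr-propyl]-2-(3-methylbut-2-enyl)-3-(triisopropylsilyloxy)phenol, via vinylketene 25 (not isolated), via alkenylcyclobutenone 26 (not isolated), via dienylketene 27 (not isolated), via cyclohexadienone 28 (not isolated)
Conditions: 24 (2 equiv), degassed toluene (0.05 M), LED 420–450 nm, rt, until N2 evolution ends; then 80–100 °C, dark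
Reagents that add atoms: none
Why: Excitation of the diazoketone expels N2 while the alkenyl group shifts from C8a to C6 (Wolff rearrangement) to give vinylketene 25, whose sp carbon C8a is attacked by the nucleophilic, prenyl-bearing alkyne carbon C8 while C6 bonds to the siloxy carbon C7, a [2+2] cycloaddition to 26. Warming opens 26 reversibly by 4π electrocyclic cleavage of C8a–C6 to dienylketene 27, ring A closes by 6π electrocyclisation (C8a–C4a) to dienone 28, and tautomerisation gives the phenol. This is the Danheiser benzannulation in its diazoketone version, known with siloxyalkynes as a route to resorcinol monosilyl ethers. No lasting stereocentre is created, since the sp3 centres of 26 and 28 vanish on aromatisation, and C3 is insulated from the reacting π system by C4 and is not enolisable, so it should keep its S configuration. Regioselectivity rests on the polarisation of the siloxyalkyne, so prenyl can only end up at C8 between O7 and O8a, and the two oxygens emerge differentiated (O7 silylated, O8a free). Chemoselectivity rests on 24 being a far better ketenophile than the prenyl and ring D alkenes, on the masked C2 alcohol, and on light that only the diazoketone should absorb.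

Step 13
Reactants: 29 6-[(2S)-3-(tert-butyldimethylsilyloxy)-2-Chr-propyl]-2-(3-methylbut-2-enyl)-3-(triisopropylsilyloxy)phenol
Product: 30 6-[(2S)-3-hydroxy-2-Chr-propyl]-2-(3-methylbut-2-enyl)-3-(triisopropylsilyloxy)phenol
Conditions: CSA (10 mol %), MeOH/CH2Cl2 1:1, 0 °C
Reagents that add atoms: none
Why: Acid-catalysed methanolysis cleaves a primary alkyl TBS ether much faster than aryl TIPS ethers, and catalytic sulfonic acid at 0 °C should be too mild to cyclise the ortho-prenylphenol or to hydrate ring D.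

Step 14
Reactants: 30 6-[(2S)-3-hydroxy-2-Chr-propyl]-2-(3-methylbut-2-enyl)-3-(triisopropylsilyloxy)phenol
Product: 32 (3S)-3-Chr-8-(3-methylbut-2-enyl)-7-(triisopropylsilyloxy)chroman, via oxyphosphonium phenoxide 31 (not isolated)
Conditions: PPh3, DIAD, THF (0.01 M), 0 °C → rt
Reagents that add atoms: triphenylphosphine c1ccc(cc1)P(c1ccccc1)c1ccccc1 (its atoms stay only in 31)
Why: Intramolecular Mitsunobu etherification, in which the O8a phenoxide displaces the activated primary carbon C2 of 31 in a 6-exo-tet closure of ring C; C3 is not a reacting centre, and the blocked O7 and O2′ exclude oligomers and the five-membered alternative.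

Step 15
Reactants: 32 (3S)-3-Chr-8-(3-methylbut-2-enyl)-7-(triisopropylsilyloxy)chroman
Product: 33 (3S)-3-(5-hydroxy-2,2-dimethyl-2H-chromen-6-yl)-8-(3-methylbut-2-enyl)chroman-7-ol (target)
Conditions: Bu4NF, AcOH, THF, 0 °C
Reagents that add atoms: none
Why: Fluoride-induced desilylation removes both aryl TIPS ethers at low temperature, the acetic acid buffer keeps the phenoxides from air oxidation, and nothing present is acidic enough to cyclise the prenylphenol.

Compound list
1 | 2,4-dihydroxybenzaldehyde | O=Cc1ccc(O)cc1O | starting material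
2 | 3-methylbut-2-enal | CC(C)=CC=O | starting material
3 | ortho-quinone methide, 2-hydroxy-3-(3-methylbut-2-enylidene)-4-oxocyclohexa-1,5-diene-1-carbaldehyde | O=CC1=C(O)C(=CC=C(C)C)C(=O)C=C1 | intermediate
4 | 5-hydroxy-2,2-dimethyl-2H-chromene-6-carbaldehyde | O=Cc1ccc2c(c1O)C=CC(C)(C)O2 | intermediate
5 | 2,2-dimethyl-5-(triisopropylsilyloxy)-2H-chromene-6-carbaldehyde | O=Cc1ccc2c(c1O[Si](C(C)C)(C(C)C)C(C)C)C=CC(C)(C)O2 | intermediate
6 | 6-(2-methoxyvinyl)-2,2-dimethyl-5-(triisopropylsilyloxy)-2H-chromene (E/Z mixture) | COC=Cc1ccc2c(c1O[Si](C(C)C)(C(C)C)C(C)C)C=CC(C)(C)O2 | intermediate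
7 | [2,2-dimethyl-5-(triisopropylsilyloxy)-2H-chromen-6-yl]acetaldehyde | O=CCc1ccc2c(c1O[Si](C(C)C)(C(C)C)C(C)C)C=CC(C)(C)O2 | intermediate
8 | [2,2-dimethyl-5-(triisopropylsilyloxy)-2H-chromen-6-yl]acetic acid | OC(=O)Cc1ccc2c(c1O[Si](C(C)C)(C(C)C)C(C)C)C=CC(C)(C)O2 | intermediate
9 | (S)-4-benzyloxazolidin-2-one | O=C1N[C@@H](Cc2ccccc2)CO1 | starting material
10 | Chr-acetic pivalic anhydride | CC(C)(C)C(=O)OC(=O)Cc1ccc2c(c1O[Si](C(C)C)(C(C)C)C(C)C)C=CC(C)(C)O2 | intermediate
11 | (S)-4-benzyl-3-(Chr-acetyl)oxazolidin-2-one | O=C(Cc1ccc2c(c1O[Si](C(C)C)(C(C)C)C(C)C)C=CC(C)(C)O2)N1[C@@H](Cc2ccccc2)COC1=O | intermediate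
12 | allyl iodide (3-iodoprop-1-ene) | C=CCI | starting material
13 | sodium Z-enolate of 11 | [Na+].[O-]/C(=C\c1ccc2c(c1O[Si](C(C)C)(C(C)C)C(C)C)C=CC(C)(C)O2)N1[C@@H](Cc2ccccc2)COC1=O | intermediate
14 | (S)-4-benzyl-3-[(2S)-2-Chr-pent-4-enoyl]oxazolidin-2-one | C=CC[C@@H](c1ccc2c(c1O[Si](C(C)C)(C(C)C)C(C)C)C=CC(C)(C)O2)C(=O)N1[C@@H](Cc2ccccc2)COC1=O | intermediate
15 | (2S)-2-Chr-pent-4-en-1-ol | C=CC[C@@H](c1ccc2c(c1O[Si](C(C)C)(C(C)C)C(C)C)C=CC(C)(C)O2)CO | intermediate
16 | tert-butyldimethyl[(2S)-2-Chr-pent-4-enyloxy]silane | C=CC[C@@H](c1ccc2c(c1O[Si](C(C)C)(C(C)C)C(C)C)C=CC(C)(C)O2)CO[Si](C)(C)C(C)(C)C | intermediate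
17 | but-3-en-2-one | C=CC(C)=O | starting material
18 | (3E,6S)-7-(tert-butyldimethylsilyloxy)-6-Chr-hept-3-en-2-one | CC(=O)/C=C/C[C@@H](c1ccc2c(c1O[Si](C(C)C)(C(C)C)C(C)C)C=CC(C)(C)O2)CO[Si](C)(C)C(C)(C)C | intermediate
19 | (5E,8S)-9-(tert-butyldimethylsilyloxy)-8-Chr-1,1,1-trifluoronon-5-ene-2,4-dione | FC(F)(F)C(=O)CC(=O)/C=C/C[C@@H](c1ccc2c(c1O[Si](C(C)C)(C(C)C)C(C)C)C=CC(C)(C)O2)CO[Si](C)(C)C(C)(C)C | intermediate
20 | (3E,6S)-7-(tert-butyldimethylsilyloxy)-6-Chr-1-diazohept-3-en-2-one | [N-]=[N+]=CC(=O)/C=C/C[C@@H](c1ccc2c(c1O[Si](C(C)C)(C(C)C)C(C)C)C=CC(C)(C)O2)CO[Si](C)(C)C(C)(C)C | intermediate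
21 | ethyl 4-methylpent-3-enoate | CCOC(=O)CC=C(C)C | starting material
22 | lithium 1,1-dibromo-5-methylhexa-1,4-dien-2-olate | [Li+].[O-]C(CC=C(C)C)=C(Br)Br | intermediate
23 | lithium 5-methylhex-4-en-1-yn-1-olate | [Li+].[O-]C#CCC=C(C)C | intermediate
24 | triisopropyl(5-methylhex-4-en-1-ynyloxy)silane | CC(C)=CCC#CO[Si](C(C)C)(C(C)C)C(C)C | intermediate
25 | vinylketene, (3E,6S)-7-(tert-butyldimethylsilyloxy)-6-Chr-hepta-1,3-dien-1-one | O=C=C/C=C/C[C@@H](c1ccc2c(c1O[Si](C(C)C)(C(C)C)C(C)C)C=CC(C)(C)O2)CO[Si](C)(C)C(C)(C)C | intermediate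
26 | 4-[(1E,4S)-5-(tert-butyldimethylsilyloxy)-4-Chr-pent-1-enyl]-2-(3-methylbut-2-enyl)-3-(triisopropylsilyloxy)cyclobut-2-en-1-one (both epimers at ring C4) | O=C1C(CC=C(C)C)=C(O[Si](C(C)C)(C(C)C)C(C)C)C1/C=C/C[C@@H](c2ccc3c(c2O[Si](C(C)C)(C(C)C)C(C)C)C=CC(C)(C)O3)CO[Si](C)(C)C(C)(C)C | intermediate
27 | dienylketene, ketene carbon C8a and C5 cis about C7=C6, C5=C4a E | O=C=C(CC=C(C)C)/C(O[Si](C(C)C)(C(C)C)C(C)C)=C\C=C\C[C@@H](c2ccc3c(c2O[Si](C(C)C)(C(C)C)C(C)C)C=CC(C)(C)O3)CO[Si](C)(C)C(C)(C)C | intermediate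
28 | 6-[(2S)-3-(tert-butyldimethylsilyloxy)-2-Chr-propyl]-2-(3-methylbut-2-enyl)-3-(triisopropylsilyloxy)cyclohexa-2,4-dien-1-one (both epimers at ring C6) | O=C1C(CC=C(C)C)=C(O[Si](C(C)C)(C(C)C)C(C)C)C=CC1C[C@@H](c2ccc3c(c2O[Si](C(C)C)(C(C)C)C(C)C)C=CC(C)(C)O3)CO[Si](C)(C)C(C)(C)C | intermediate
29 | 6-[(2S)-3-(tert-butyldimethylsilyloxy)-2-Chr-propyl]-2-(3-methylbut-2-enyl)-3-(triisopropylsilyloxy)phenol | CC(C)=CCc1c(O[Si](C(C)C)(C(C)C)C(C)C)ccc(C[C@@H](c2ccc3c(c2O[Si](C(C)C)(C(C)C)C(C)C)C=CC(C)(C)O3)CO[Si](C)(C)C(C)(C)C)c1O | intermediate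
30 | 6-[(2S)-3-hydroxy-2-Chr-propyl]-2-(3-methylbut-2-enyl)-3-(triisopropylsilyloxy)phenol | CC(C)=CCc1c(O[Si](C(C)C)(C(C)C)C(C)C)ccc(C[C@@H](c2ccc3c(c2O[Si](C(C)C)(C(C)C)C(C)C)C=CC(C)(C)O3)CO)c1O | intermediate
31 | oxyphosphonium phenoxide of 30 (C2–O–PPh3 cation, O8a anion) | CC(C)=CCc1c(O[Si](C(C)C)(C(C)C)C(C)C)ccc(C[C@@H](c2ccc3c(c2O[Si](C(C)C)(C(C)C)C(C)C)C=CC(C)(C)O3)CO[P+](c2ccccc2)(c2ccccc2)c2ccccc2)c1[O-] | intermediate
32 | (3S)-3-Chr-8-(3-methylbut-2-enyl)-7-(triisopropylsilyloxy)chroman | CC(C)=CCc1c(O[Si](C(C)C)(C(C)C)C(C)C)ccc2c1OC[C@H](c1ccc3c(c1O[Si](C(C)C)(C(C)C)C(C)C)C=CC(C)(C)O3)C2 | intermediate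
33 | (3S)-3-(5-hydroxy-2,2-dimethyl-2H-chromen-6-yl)-8-(3-methylbut-2-enyl)chroman-7-ol | CC(C)=CCc1c(O)ccc2c1OC[C@H](c1ccc3c(c1O)C=CC(C)(C)O3)C2 | target

Total step count: 15. Longest linear sequence: 14 steps (steps 1–10 and 12–15, from 1); step 11 is the one-step side branch.

Steps most likely to fail

1. Step 12.
- What may go wrong: stray short-wave light may open ring D electrocyclically, with an irreversible hydrogen shift to follow.
- Light-induced E→Z isomerisation of the enone may be followed by a 1,5-hydrogen shift in the Z-vinylketene.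
- The ketene may dimerise, or the freshly formed phenol may be acylated by it.
- Thermal opening of the cyclobutenone may remain incomplete.
- Fallback without light: it sets out from 16 and comes back at vinylketene 25, bypassing steps 9 and 10. Cross-metathesis of 16 with but-3-enoic acid (second-generation Grubbs catalyst, CH2Cl2, 40 °C) would give (3E,6S)-7-(tert-butyldimethylsilyloxy)-6-Chr-hept-3-enoic acid F1. 1-Chloro-N,N,2-trimethylprop-1-en-1-amine (CH2Cl2, 0 °C) would convert it under neutral conditions into (3E,6S)-7-(tert-butyldimethylsilyloxy)-6-Chr-hept-3-enoyl chloride F2. Slow addition of F2 to i-Pr2NEt and 24 in toluene at 80–100 °C would release 25 by dehydrochlorination, a known source of vinylketenes. The sequence 26, 27, 28, 29 then runs purely thermally.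

2. Step 11.
- What may go wrong: the β,γ-unsaturated ester may be deprotonated at its α-carbon in competition with carbenoid addition.
- Silylation may occur at carbon instead of oxygen.
- The siloxyalkyne may be lost by hydrolysis during purification.
- Fallback by oxidation of an acetylide instead of a carbenoid rearrangement: it sets out from 21 and comes back at ynolate 23. i-Bu2AlH (CH2Cl2, −78 °C) would give 4-methylpent-3-enal F3. Ramirez olefination (CBr4, PPh3, CH2Cl2, 0 °C) would give 1,1-dibromo-5-methylhexa-1,4-diene F4. n-BuLi (2 equiv, THF, −78 °C, the second stage of a Corey–Fuchs sequence) would give lithium 5-methylhex-4-en-1-ynide F5. Lithium tert-butyl peroxide (t-BuOOH, LiN(SiMe3)2, THF, −78 → 0 °C) would oxidise F5 to 23. Silylation then follows as in step 11.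

3. Step 3.
- What may go wrong: hydrolysis of the aryl-conjugated enol ether may be slow, so that hydration or oligomerisation of ring D competes.
- The electron-rich arylacetaldehyde may self-condense or oxidise in air during handling.
- Fallback without aqueous acid and without an isolated aldehyde: it sets out from 5 and comes back at acid 8, bypassing 7 and step 4. Wittig methylenation (MePPh3Br, KOtBu, THF, 0 °C) would give 2,2-dimethyl-5-(triisopropylsilyloxy)-6-vinyl-2H-chromene F6. 9-BBN (THF, rt) should add only to the terminal alkene to give 9-(2-Chr-ethyl)-9-borabicyclo[3.3.1]nonane F7. NaBO3·4H2O would oxidise F7 to 2-Chr-ethanol F8. TEMPO (cat.), PhI(OAc)2, MeCN/H2O would then take F8 to 8.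

Further compounds
F1 | step 12 | (3E,6S)-7-(tert-butyldimethylsilyloxy)-6-Chr-hept-3-enoic acid | OC(=O)C/C=C/C[C@@H](c1ccc2c(c1O[Si](C(C)C)(C(C)C)C(C)C)C=CC(C)(C)O2)CO[Si](C)(C)C(C)(C)C
F2 | step 12 | (3E,6S)-7-(tert-butyldimethylsilyloxy)-6-Chr-hept-3-enoyl chloride | ClC(=O)C/C=C/C[C@@H](c1ccc2c(c1O[Si](C(C)C)(C(C)C)C(C)C)C=CC(C)(C)O2)CO[Si](C)(C)C(C)(C)C
F3 | step 11 | 4-methylpent-3-enal | CC(C)=CCC=O
F4 | step 11 | 1,1-dibromo-5-methylhexa-1,4-diene | CC(C)=CCC=C(Br)Br
F5 | step 11 | lithium 5-methylhex-4-en-1-ynide | [Li+].[C-]#CCC=C(C)C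
F6 | step 3 | 2,2-dimethyl-5-(triisopropylsilyloxy)-6-vinyl-2H-chromene | C=Cc1ccc2c(c1O[Si](C(C)C)(C(C)C)C(C)C)C=CC(C)(C)O2
F7 | step 3 | 9-(2-Chr-ethyl)-9-borabicyclo[3.3.1]nonane | C1CC2CCCC(C1)B2CCc1ccc2c(c1O[Si](C(C)C)(C(C)C)C(C)C)C=CC(C)(C)O2
F8 | step 3 | 2-Chr-ethanol | OCCc1ccc2c(c1O[Si](C(C)C)(C(C)C)C(C)C)C=CC(C)(C)O2
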